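## Retrosynthetic overview

1. Numbering: ring A = lactone O–C3(=O)–C2=C1–C10–C5–C4(Me)2; ring B = C5–C6–C7–C8–C9–C10; ring C = C8–C9–C11–C12–C13–C14; ring D = C12–C13–C14–C15–C16–C17.
2. Last disconnection: C8–C14 (ring C, the bicyclo[3.3.1]nonane). Acid closure of a C8=C9 alkene onto C14 of a dearomatised ring D sets C9, C8 and C14.
3. Key disconnection: C6–C7 (ring B) together with C11–C12. The enabling feature is that C7, C8, C9 and C11 form a four-carbon unit hung on C10, between C6 (on ring A) and C12 (on ring D). As a 3-methylbuta-1,3-dien-2-yl group it accepts a C6 radical at C7, which closes ring B, and passes the resulting C8–C9–C11 allyl unit through palladium to C12 of the ring D dienolate.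
4. Ring A: benzoic acid, Birch reductive methylation (dearomatisation, C10), desymmetrising copper-catalysed conjugate addition (C5), Baeyer–Villiger oxidation. Ring D: atraric acid, C-methylation, hydroxylative dearomatisation (C16).
5. Order of ring formation: A and D separately, then B (key step, joins the two fragments), then C.

Key step: step 18

Remark: the enantiomer of the copper ligand (step 5) and of the iodyl reagent (step 16) is taken to be the one that gives the configuration drawn, to be fixed by a short screen; the carbinol centre made in step 11 is left uncontrolled because step 12 removes it; faces of rings A to C are named relative to the C10 methyl group.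

## Route

Step 1
Reactants: 1 benzoic acid
Product: 2 1-methylcyclohexa-2,5-diene-1-carboxylic acid
Conditions: Li, NH3 (l)/THF, −78 °C; MeI; aq. HCl
Reagents that add atoms: iodomethane, CI
Why: Birch reduction gives the carboxylate-stabilised ipso carbanion, which is methylated at that carbon (Birch reductive alkylation), so the flat arene becomes the ring A carbocycle with the future quaternary C10 and its methyl group.

Step 2
Reactants: 2 1-methylcyclohexa-2,5-diene-1-carboxylic acid
Product: 3 1-(1-methylcyclohexa-2,5-dien-1-yl)ethan-1-one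
Conditions: MeLi (2.2 equiv), Et2O, 0 °C to rt; aq. NH4Cl
Reagents that add atoms: methyllithium, [Li]C
Why: addition of an organolithium to the lithium carboxylate stops at the dilithium gem-diolate, which gives the methyl ketone on work-up (carboxylic acid to ketone).

Step 3
Reactants: 3 1-(1-methylcyclohexa-2,5-dien-1-yl)ethan-1-one
Product: 4 2-methyl-2-(1-methylcyclohexa-2,5-dien-1-yl)-1,3-dioxolane
Conditions: TMSOCH2CH2OTMS, TMSOTf (5 mol %), CH2Cl2, −78 to −20 °C
Reagents that add atoms: 1,2-bis(trimethylsilyloxy)ethane, C[Si](C)(C)OCCO[Si](C)(C)C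
Why: silyl-triflate-catalysed ketalisation runs under aprotic conditions that should leave the skipped diene alone; the dioxolane masks the enolisable acetyl group and serves later as the bulky substituent on C10.

Step 4
Reactants: 4 2-methyl-2-(1-methylcyclohexa-2,5-dien-1-yl)-1,3-dioxolane
Product: 5 4-methyl-4-(2-methyl-1,3-dioxolan-2-yl)cyclohexa-2,5-dien-1-one
Conditions: Rh2(cap)4 (dirhodium tetracaprolactamate, 1 mol %), t-BuOOH, K2CO3, CH2Cl2, rt
Reagents that add atoms: tert-butyl hydroperoxide, CC(C)(C)OO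
Why: the doubly allylic CH2 has the weakest C–H bonds and should be oxidised to the ketone (allylic oxidation with a dirhodium carboxamidate and hydroperoxide); the quaternary carbon blocks aromatisation, giving the prochiral cross-conjugated dienone.

Step 5
Reactants: 5 4-methyl-4-(2-methyl-1,3-dioxolan-2-yl)cyclohexa-2,5-dien-1-one
Product: 6 (4R,5R)-5-{[dimethyl(phenyl)silyl]methyl}-4-methyl-4-(2-methyl-1,3-dioxolan-2-yl)cyclohex-2-en-1-one
Conditions: PhMe2SiCH2MgCl (1.3 equiv), CuBr·SMe2 (5 mol %), Josiphos ligand (6 mol %), t-BuOMe, −78 °C; aq. NH4Cl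
Reagents that add atoms: [dimethyl(phenyl)silyl]methylmagnesium chloride, C[Si](C)(C[Mg]Cl)c1ccccc1
Why: copper-catalysed asymmetric conjugate addition desymmetrises the dienone; the nucleophile should add anti to the quaternary ketal substituent (C6 trans to the future C9) and the chiral diphosphine–copper catalyst selects one enantiotopic enone, which fixes C10 and C5 together.

Step 6
Reactants: 6 (4R,5R)-5-{[dimethyl(phenyl)silyl]methyl}-4-methyl-4-(2-methyl-1,3-dioxolan-2-yl)cyclohex-2-en-1-one
Product: 8 (4R,5R)-5-{[dimethyl(phenyl)silyl]methyl}-4,6,6-trimethyl-4-(2-methyl-1,3-dioxolan-2-yl)cyclohex-2-en-1-one, via monomethyl enone 7 (not isolated)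
Conditions: KHMDS (1.2 equiv), MeI, THF, −78 °C; then KHMDS (1.3 equiv), MeI, −78 to 0 °C
Reagents that add atoms: iodomethane, CI
Why: because C10 is quaternary the enone can enolise only at the alpha-prime CH2, so two successive kinetic enolate alkylations should install the C4 gem-dimethyl group.

Step 7
Reactants: 8 (4R,5R)-5-{[dimethyl(phenyl)silyl]methyl}-4,6,6-trimethyl-4-(2-methyl-1,3-dioxolan-2-yl)cyclohex-2-en-1-one
Product: 9 (5R,6S)-6-{[dimethyl(phenyl)silyl]methyl}-5,7,7-trimethyl-5-(2-methyl-1,3-dioxolan-2-yl)-6,7-dihydrooxepin-2(5H)-one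
Conditions: m-CPBA (2.5 equiv), NaHCO3, CH2Cl2, 0 to 40 °C
Reagents that add atoms: 3-chloroperoxybenzoic acid, OOC(=O)c1cccc(Cl)c1
Why: Baeyer–Villiger oxidation with migration of the tertiary C4 in preference to the vinyl carbon gives the α,β-unsaturated ε-lactone of ring A; the electron-poor alkene and the arylsilane are inert to the buffered peracid.

Step 8
Reactants: 9 (5R,6S)-6-{[dimethyl(phenyl)silyl]methyl}-5,7,7-trimethyl-5-(2-methyl-1,3-dioxolan-2-yl)-6,7-dihydrooxepin-2(5H)-one
Product: 10 (5R,6R)-6-(hydroxymethyl)-5,7,7-trimethyl-5-(2-methyl-1,3-dioxolan-2-yl)-6,7-dihydrooxepin-2(5H)-one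
Conditions: KBr, NaOAc, AcOOH, AcOH, 0 °C to rt; aq. Na2S2O3
Reagents that add atoms: peracetic acid, CC(=O)OO
Why: Fleming–Tamao oxidation (ipso-bromodesilylation of the phenyl group, then peracid-induced shift of C6 from silicon to oxygen) turns the C–Si bond into the primary alcohol, while the acetate buffer should keep the hindered dioxolane in place so that the alcohol never meets a free ketone.

Step 9
Reactants: 10 (5R,6R)-6-(hydroxymethyl)-5,7,7-trimethyl-5-(2-methyl-1,3-dioxolan-2-yl)-6,7-dihydrooxepin-2(5H)-one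
Product: 11 (5R,6S)-6-(iodomethyl)-5,7,7-trimethyl-5-(2-methyl-1,3-dioxolan-2-yl)-6,7-dihydrooxepin-2(5H)-one
Conditions: I2, PPh3, imidazole, toluene, 60 °C
Reagents that add atoms: iodine, II
Why: Appel iodination through the alkoxyphosphonium salt and SN2 displacement by iodide gives the radical precursor at C6 without touching C5, and with the ketone still masked no cyclic hemiketal or enol ether can divert the alcohol.

Step 10
Reactants: 11 (5R,6S)-6-(iodomethyl)-5,7,7-trimethyl-5-(2-methyl-1,3-dioxolan-2-yl)-6,7-dihydrooxepin-2(5H)-one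
Product: 12 (5R,6S)-5-acetyl-6-(iodomethyl)-5,7,7-trimethyl-6,7-dihydrooxepin-2(5H)-one
Conditions: 1 M HCl, THF, rt to 40 °C
Reagents that add atoms: water, O
Why: acid-catalysed acetal hydrolysis frees the methyl ketone, and the primary iodide and the lactone should be inert to dilute aqueous acid at this temperature.

Step 11
Reactants: 12 (5R,6S)-5-acetyl-6-(iodomethyl)-5,7,7-trimethyl-6,7-dihydrooxepin-2(5H)-one
Product: 13 (5R,6S)-5-(2-hydroxy-3-methylbut-3-en-2-yl)-6-(iodomethyl)-5,7,7-trimethyl-6,7-dihydrooxepin-2(5H)-one (both epimers at the carbinol carbon)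
Conditions: CH2=C(CH3)MgBr, CeCl3, THF, −78 °C; aq. NH4Cl at −78 °C
Reagents that add atoms: isopropenylmagnesium bromide, C=C(C)[Mg]Br
Why: the organocerium reagent should add 1,2 to the hindered, enolisable methyl ketone much faster than to the conjugated lactone or the alkyl iodide at −78 °C (organocerium carbonyl addition).

Step 12
Reactants: 13 (5R,6S)-5-(2-hydroxy-3-methylbut-3-en-2-yl)-6-(iodomethyl)-5,7,7-trimethyl-6,7-dihydrooxepin-2(5H)-one
Product: 14 (5R,6S)-6-(iodomethyl)-5,7,7-trimethyl-5-(3-methylbuta-1,3-dien-2-yl)-6,7-dihydrooxepin-2(5H)-one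
Conditions: Burgess reagent, benzene, 50 °C
Reagents that add atoms: none
Why: Burgess dehydration (syn elimination of the sulfamate ester) can take a hydrogen only from the carbinol methyl group, since the other two neighbours carry none, so the 2,3-disubstituted buta-1,3-diene should form regiospecifically.

Step 13
Reactants: 15 methyl 2,4-dihydroxy-3,6-dimethylbenzoate (atraric acid)
Product: 16 methyl 5-formyl-2,4-dihydroxy-3,6-dimethylbenzoate
Conditions: Cl2CHOMe, TiCl4, CH2Cl2, 0 °C; ice water
Reagents that add atoms: dichloromethyl methyl ether, COC(Cl)Cl; water, O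
Why: Rieche formylation (Friedel–Crafts reaction of the dichloromethyl ether–TiCl4 complex) attacks the only free ring position, which is ortho to one hydroxyl and para to the other.

Step 14
Reactants: 16 methyl 5-formyl-2,4-dihydroxy-3,6-dimethylbenzoate
Product: 17 methyl 2,4-dihydroxy-3,5,6-trimethylbenzoate
Conditions: H2 (1 atm), Pd/C (10%), AcOH, rt
Reagents that add atoms: none
Why: hydrogenolysis of the electron-rich hydroxybenzaldehyde through the benzylic alcohol gives the C12 methyl group.

Step 15
Reactants: 17 methyl 2,4-dihydroxy-3,5,6-trimethylbenzoate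
Product: 18 methyl 4-[(tert-butyldimethylsilyl)oxy]-2-hydroxy-3,5,6-trimethylbenzoate
Conditions: TBSCl, imidazole, DMF, rt
Reagents that add atoms: tert-butyldimethylsilyl chloride, CC(C)(C)[Si](C)(C)Cl
Why: the 2-hydroxyl is held in a hydrogen bond to the ester carbonyl, so silylation should occur at the 4-hydroxyl; this leaves the 2-hydroxyl as the only free phenol to direct the next oxidation.

Step 16
Reactants: 18 methyl 4-[(tert-butyldimethylsilyl)oxy]-2-hydroxy-3,5,6-trimethylbenzoate
Product: 19 methyl (5S)-4-[(tert-butyldimethylsilyl)oxy]-5-hydroxy-2,3,5-trimethyl-6-oxocyclohexa-1,3-diene-1-carboxylate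
Conditions: (S)-4-isopropyl-2-(2-iodoxyphenyl)-4,5-dihydrooxazole (1.2 equiv), DMF, −25 °C; aq. Na2S2O3
Reagents that add atoms: (S)-4-isopropyl-2-(2-iodoxyphenyl)-4,5-dihydrooxazole, CC(C)[C@H]1COC(=N1)c1ccccc1I(=O)=O
Why: hydroxylative phenol dearomatisation: the free phenol binds the pentavalent iodine reagent and oxygen is delivered to the ortho carbon that bears the methyl group (the other ortho carbon bears the ester), with the chiral oxazoline on iodine choosing the face so that C16 is set as S.

Step 17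
Reactants: 19 methyl (5S)-4-[(tert-butyldimethylsilyl)oxy]-5-hydroxy-2,3,5-trimethyl-6-oxocyclohexa-1,3-diene-1-carboxylate
Product: 21 methyl (5S)-4-hydroxy-2,3,5-trimethyl-6-oxo-5-[(triethylsilyl)oxy]cyclohexa-1,3-diene-1-carboxylate, via bis-silyl quinol 20 (not isolated)
Conditions: TESOTf, 2,6-lutidine, CH2Cl2, −78 to 0 °C; then K2CO3, MeOH, 0 °C; pH 5 buffer
Reagents that add atoms: triethylsilyl trifluoromethanesulfonate, CC[Si](CC)(CC)OS(=O)(=O)C(F)(F)F
Why: the silyl triflate silylates the tertiary alcohol, and methanolysis then cleaves only the vinylogous silyl ester at O17, which is far more labile than a tertiary alkyl silyl ether, freeing the vinylogous acid.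

Step 18
Reactants: 14 (5R,6S)-6-(iodomethyl)-5,7,7-trimethyl-5-(3-methylbuta-1,3-dien-2-yl)-6,7-dihydrooxepin-2(5H)-one; 21 methyl (5S)-4-hydroxy-2,3,5-trimethyl-6-oxo-5-[(triethylsilyl)oxy]cyclohexa-1,3-diene-1-carboxylate
Product: 22 methyl (3R,5S)-2,3,5-trimethyl-4,6-dioxo-3-{[(5aR,9aS)-1,1,5a,7-tetramethyl-3-oxo-1,3,5a,8,9,9a-hexahydro-2-benzoxepin-6-yl]methyl}-5-[(triethylsilyl)oxy]cyclohex-1-ene-1-carboxylate
Conditions: Pd(PPh3)4 (10 mol %), Cs2CO3, 1,4-dioxane, 456 nm LEDs, rt, degassed
Reagents that add atoms: none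
Why: Proposed new method: blue-light-excited zerovalent palladium abstracts the iodine atom of 14 to give the primary C6 radical, which closes ring B by 6-endo-trig attack on the terminal C7 of the diene (chair transition state, C6 radical and diene both equatorial on ring A), the only mode that leaves a stabilised C8–C9–C11 allyl radical; this radical is captured by monovalent palladium as the π-allyl complex of divalent palladium. The caesium dienolate of 21 then attacks the unsubstituted C11 terminus through C12 (Tsuji–Trost alkylation), which forms the C11–C12 bond, leaves the tetrasubstituted C8=C9 alkene needed for step 19 and returns zerovalent palladium. The closest known reactions are the visible-light palladium-catalysed 1,4-carbofunctionalisation of 1,3-dienes with unactivated alkyl iodides and a nucleophile, and alkyl-Heck cyclisations; new here are the intramolecular radical step and a dearomatised vinylogous acid as the soft carbon nucleophile. C5 and C10 are carried in unchanged, and the new quaternary C12 is set by ring D itself, the allyl unit approaching the planar dienolate anti to the bulky C16 triethylsilyloxy group (3R). The step needs C- over O-allylation (an O-allyl enol ether should re-ionise under the catalyst and funnel to the C-allyl product), C12 over C14 attack (C14 is more hindered and carries the ester) and C11 over C8 attack on the allyl unit (C8 is fully substituted).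

Step 19
Reactants: 22 methyl (3R,5S)-2,3,5-trimethyl-4,6-dioxo-3-{[(5aR,9aS)-1,1,5a,7-tetramethyl-3-oxo-1,3,5a,8,9,9a-hexahydro-2-benzoxepin-6-yl]methyl}-5-[(triethylsilyl)oxy]cyclohex-1-ene-1-carboxylate
Product: 24 the target meroterpenoid (free 16-hydroxyl compound), via silyl ether 23 (not isolated)
Conditions: SnCl4 (2 equiv), wet CH2Cl2, −78 to −20 °C; aq. NaHCO3; then Et3N·3HF, MeCN, rt
Reagents that add atoms: none
Why: SnCl4 chelates the C15 ketone and the ester and enolises the C13 methyl group to the cross-conjugated tin dienolate with release of HCl, which protonates C8=C9 at C9 on the face anti to the C10 methyl, and the tertiary C8 cation is then captured, again anti to the C10 methyl, by C14 of the dienolate (which leaves the exocyclic C13 methylene) in a proton-initiated cation–olefin cyclisation terminated by a β-keto ester enol, closing ring C as a chair and forming the bicyclo[3.3.1]nonane with C9, C8 and C14 set under the control of C10 and C12; fluoride then frees the C16 hydroxyl.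

## Compound list

1 | benzoic acid | OC(=O)c1ccccc1 | starting material
2 | 1-methylcyclohexa-2,5-diene-1-carboxylic acid | CC1(C(=O)O)C=CCC=C1 | intermediate
3 | 1-(1-methylcyclohexa-2,5-dien-1-yl)ethan-1-one | CC(=O)C1(C)C=CCC=C1 | intermediate
4 | 2-methyl-2-(1-methylcyclohexa-2,5-dien-1-yl)-1,3-dioxolane | CC1(OCCO1)C1(C)C=CCC=C1 | intermediate
5 | 4-methyl-4-(2-methyl-1,3-dioxolan-2-yl)cyclohexa-2,5-dien-1-one | CC1(OCCO1)C1(C)C=CC(=O)C=C1 | intermediate
6 | (4R,5R)-5-{[dimethyl(phenyl)silyl]methyl}-4-methyl-4-(2-methyl-1,3-dioxolan-2-yl)cyclohex-2-en-1-one | CC1(OCCO1)[C@]2(C)C=CC(=O)C[C@H]2C[Si](C)(C)c3ccccc3 | intermediate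
7 | monomethyl enone: (4R,5R)-5-{[dimethyl(phenyl)silyl]methyl}-4,6-dimethyl-4-(2-methyl-1,3-dioxolan-2-yl)cyclohex-2-en-1-one, both C6 epimers | CC1(OCCO1)[C@]2(C)C=CC(=O)C(C)[C@H]2C[Si](C)(C)c3ccccc3 | intermediate
8 | (4R,5R)-5-{[dimethyl(phenyl)silyl]methyl}-4,6,6-trimethyl-4-(2-methyl-1,3-dioxolan-2-yl)cyclohex-2-en-1-one | CC1(OCCO1)[C@]2(C)C=CC(=O)C(C)(C)[C@H]2C[Si](C)(C)c3ccccc3 | intermediate
9 | (5R,6S)-6-{[dimethyl(phenyl)silyl]methyl}-5,7,7-trimethyl-5-(2-methyl-1,3-dioxolan-2-yl)-6,7-dihydrooxepin-2(5H)-one | CC1(OCCO1)[C@]2(C)C=CC(=O)OC(C)(C)[C@H]2C[Si](C)(C)c3ccccc3 | intermediate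
10 | (5R,6R)-6-(hydroxymethyl)-5,7,7-trimethyl-5-(2-methyl-1,3-dioxolan-2-yl)-6,7-dihydrooxepin-2(5H)-one | CC1(OCCO1)[C@]2(C)C=CC(=O)OC(C)(C)[C@H]2CO | intermediate
11 | (5R,6S)-6-(iodomethyl)-5,7,7-trimethyl-5-(2-methyl-1,3-dioxolan-2-yl)-6,7-dihydrooxepin-2(5H)-one | CC1(OCCO1)[C@]2(C)C=CC(=O)OC(C)(C)[C@H]2CI | intermediate
12 | (5R,6S)-5-acetyl-6-(iodomethyl)-5,7,7-trimethyl-6,7-dihydrooxepin-2(5H)-one | CC(=O)[C@]1(C)C=CC(=O)OC(C)(C)[C@H]1CI | intermediate
13 | (5R,6S)-5-(2-hydroxy-3-methylbut-3-en-2-yl)-6-(iodomethyl)-5,7,7-trimethyl-6,7-dihydrooxepin-2(5H)-one, both epimers at the carbinol carbon | C=C(C)C(C)(O)[C@]1(C)C=CC(=O)OC(C)(C)[C@H]1CI | intermediate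
14 | (5R,6S)-6-(iodomethyl)-5,7,7-trimethyl-5-(3-methylbuta-1,3-dien-2-yl)-6,7-dihydrooxepin-2(5H)-one | C=C(C)C(=C)[C@]1(C)C=CC(=O)OC(C)(C)[C@H]1CI | intermediate
15 | methyl 2,4-dihydroxy-3,6-dimethylbenzoate (atraric acid) | COC(=O)c1c(C)cc(O)c(C)c1O | starting material
16 | methyl 5-formyl-2,4-dihydroxy-3,6-dimethylbenzoate | COC(=O)c1c(C)c(C=O)c(O)c(C)c1O | intermediate
17 | methyl 2,4-dihydroxy-3,5,6-trimethylbenzoate | COC(=O)c1c(C)c(C)c(O)c(C)c1O | intermediate
18 | methyl 4-[(tert-butyldimethylsilyl)oxy]-2-hydroxy-3,5,6-trimethylbenzoate | COC(=O)c1c(C)c(C)c(O[Si](C)(C)C(C)(C)C)c(C)c1O | intermediate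
19 | methyl (5S)-4-[(tert-butyldimethylsilyl)oxy]-5-hydroxy-2,3,5-trimethyl-6-oxocyclohexa-1,3-diene-1-carboxylate | COC(=O)C1=C(C)C(C)=C(O[Si](C)(C)C(C)(C)C)[C@](C)(O)C1=O | intermediate
20 | bis-silyl quinol: methyl (5S)-4-[(tert-butyldimethylsilyl)oxy]-2,3,5-trimethyl-6-oxo-5-[(triethylsilyl)oxy]cyclohexa-1,3-diene-1-carboxylate | COC(=O)C1=C(C)C(C)=C(O[Si](C)(C)C(C)(C)C)[C@](C)(O[Si](CC)(CC)CC)C1=O | intermediate
21 | methyl (5S)-4-hydroxy-2,3,5-trimethyl-6-oxo-5-[(triethylsilyl)oxy]cyclohexa-1,3-diene-1-carboxylate | COC(=O)C1=C(C)C(C)=C(O)[C@](C)(O[Si](CC)(CC)CC)C1=O | intermediate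
22 | methyl (3R,5S)-2,3,5-trimethyl-4,6-dioxo-3-{[(5aR,9aS)-1,1,5a,7-tetramethyl-3-oxo-1,3,5a,8,9,9a-hexahydro-2-benzoxepin-6-yl]methyl}-5-[(triethylsilyl)oxy]cyclohex-1-ene-1-carboxylate | CC1=C(C(=O)OC)C(=O)[C@@](C)(O[Si](CC)(CC)CC)C(=O)[C@]1(C)CC2=C(C)CC[C@@H]3C(C)(C)OC(=O)C=C[C@@]23C | intermediate
23 | silyl ether: the 16-O-triethylsilyl ether of the target 24, (5S,8S,9S,10S,12R,14R,16S) in the overview numbering | C=C1[C@@]2(C)C[C@H]3[C@]4(C)C=CC(=O)OC(C)(C)[C@H]4CC[C@]3(C)[C@]1(C(=O)OC)C(=O)[C@@](C)(O[Si](CC)(CC)CC)C2=O | intermediate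
24 | target meroterpenoid: the tetracyclic methyl ester with the ring A α,β-unsaturated ε-lactone, the 13-methylidene group, the 15,17-diketone and the free 16-hydroxyl, (5S,8S,9S,10S,12R,14R,16S) in the overview numbering | C=C1[C@@]2(C)C[C@H]3[C@]4(C)C=CC(=O)OC(C)(C)[C@H]4CC[C@]3(C)[C@]1(C(=O)OC)C(=O)[C@@](C)(O)C2=O | target

## Step count and risks

Total step count: 19. Longest linear sequence: 14 steps (steps 1–12, 18 and 19).

Step 18 (most likely to fail). The allyl-palladium intermediate may lose a β-hydrogen before the dienolate arrives (alkyl-Heck outcome), the dienolate may be allylated on oxygen, or it may decompose under irradiation. The fallback separates ring closure from fragment union and sets out from 14. A tin hydride radical cyclisation in the presence of TEMPO (Bu3SnH, TEMPO, benzene, 70 °C) should give the same 6-endo closure, with the allyl radical trapped at its primary C11 end as the alkoxyamine (5aR,9aS)-1,1,5a,7-tetramethyl-6-{[(2,2,6,6-tetramethylpiperidin-1-yl)oxy]methyl}-5a,8,9,9a-tetrahydro-2-benzoxepin-3(1H)-one F1. Zinc in acetic acid cleaves the N–O bond to the allylic alcohol (5aR,9aS)-6-(hydroxymethyl)-1,1,5a,7-tetramethyl-5a,8,9,9a-tetrahydro-2-benzoxepin-3(1H)-one F2. Methyl chloroformate and pyridine give [(5aR,9aS)-1,1,5a,7-tetramethyl-3-oxo-1,3,5a,8,9,9a-hexahydro-2-benzoxepin-6-yl]methyl methyl carbonate F3. A thermal Tsuji–Trost alkylation of 21 with this carbonate (Pd(PPh3)4, THF, rt) then comes back to the route at 22.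

Step 19. The C8 cation may be captured with poor facial selectivity (cis B/C fusion), or the acid may ionise the tertiary alkyl–oxygen bond of the lactone before the alkene reacts. The fallback sets out from 22 and pre-forms the nucleophile so that much less acid is needed. TESOTf and Et3N (CH2Cl2, −78 °C) give the extended silyl dienol ether methyl (3R,5R)-3,5-dimethyl-6-methylidene-4-oxo-5-{[(5aR,9aS)-1,1,5a,7-tetramethyl-3-oxo-1,3,5a,8,9,9a-hexahydro-2-benzoxepin-6-yl]methyl}-2,3-bis[(triethylsilyl)oxy]cyclohex-1-ene-1-carboxylate F4, which already holds the exocyclic methylene. Triflimide (Tf2NH, CH2Cl2, −78 °C) then protonates C9, the silyl enol ether carbon C14 captures the C8 cation in a Mukaiyama-type alkylation to give 23, and Et3N·3HF, added to the same mixture, comes back to the route at 24.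

Step 16. The chiral iodine reagent may transfer oxygen with low enantioselectivity to this hindered, hydrogen-bonded phenol. The fallback sets out from 18 and uses resolution instead of reagent control. Stabilised 2-iodoxybenzoic acid (SIBX, THF, rt; reductive work-up) should give the racemic quinol methyl 4-[(tert-butyldimethylsilyl)oxy]-5-hydroxy-2,3,5-trimethyl-6-oxocyclohexa-1,3-diene-1-carboxylate F5, and preparative chromatography on a chiral stationary phase separates the enantiomers, which comes back to the route at 19.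

## Further compounds

F1 | step 18 | (5aR,9aS)-1,1,5a,7-tetramethyl-6-{[(2,2,6,6-tetramethylpiperidin-1-yl)oxy]methyl}-5a,8,9,9a-tetrahydro-2-benzoxepin-3(1H)-one | CC1(C)CCCC(C)(C)N1OCC1=C(C)CC[C@@H]2C(C)(C)OC(=O)C=C[C@@]12C
F2 | step 18 | (5aR,9aS)-6-(hydroxymethyl)-1,1,5a,7-tetramethyl-5a,8,9,9a-tetrahydro-2-benzoxepin-3(1H)-one | OCC1=C(C)CC[C@@H]2C(C)(C)OC(=O)C=C[C@@]12C
F3 | step 18 | [(5aR,9aS)-1,1,5a,7-tetramethyl-3-oxo-1,3,5a,8,9,9a-hexahydro-2-benzoxepin-6-yl]methyl methyl carbonate | COC(=O)OCC1=C(C)CC[C@@H]2C(C)(C)OC(=O)C=C[C@@]12C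
F4 | step 19 | methyl (3R,5R)-3,5-dimethyl-6-methylidene-4-oxo-5-{[(5aR,9aS)-1,1,5a,7-tetramethyl-3-oxo-1,3,5a,8,9,9a-hexahydro-2-benzoxepin-6-yl]methyl}-2,3-bis[(triethylsilyl)oxy]cyclohex-1-ene-1-carboxylate | C=C1C(C(=O)OC)=C(O[Si](CC)(CC)CC)[C@@](C)(O[Si](CC)(CC)CC)C(=O)[C@]1(C)CC2=C(C)CC[C@@H]3C(C)(C)OC(=O)C=C[C@@]23C
F5 | step 16 | racemic methyl 4-[(tert-butyldimethylsilyl)oxy]-5-hydroxy-2,3,5-trimethyl-6-oxocyclohexa-1,3-diene-1-carboxylate | COC(=O)C1=C(C)C(C)=C(O[Si](C)(C)C(C)(C)C)C(C)(O)C1=O
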